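The oxolane is opened at O1–C2. This leads back to an open-chain γ-hydroxy aryl ketone whose C3 and C4 centres are already in place. In one operation Et3SiH and BF3·OEt2 let the C5 hydroxyl close onto the ketone, ionise the hemiketal and put hydride on C2. That creates the ring, the O1–C2 bond and the last stereocentre. The step exploits the cis arrangement of the C3 silyloxymethyl and C4 benzyl groups on the oxolane ring. They screen one face of planar C2, so hydride enters opposite and the aryl group ends all-cis. The precursor, a tert-butyldiphenylsilyl-protected (2R,3R)-hydroxy ketone, comes from a cis-lactone and an aryllithium.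

Key step: step 8

Remark on the structures: CIP analysis of the target gives 2R,3R,4R, with aryl, hydroxymethyl and benzyl groups on one face of the ring. The hydroxy ketone (2R,3R; anti in the zigzag chain, which is cis on the ring) and the ring-closed silyl ether (2R,3R,4R) match this configuration, so no structure needs correcting. The oxolane numbering of the target (O1, C2–C5) is used for all intermediates.

Remark on the design:
- A tert-butyldiphenylsilyl ether is used instead of a tert-butyldimethylsilyl ether. A primary tert-butyldimethylsilyl ether is at risk from BF3·OEt2 and from migration to the C5 alkoxide in the aryllithium step. The larger group also strengthens the facial bias.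
- The cis-lactone is reached from a trans-lactone acid by moving the lactone carbonyl from C5 to C2. C3 is therefore set by an auxiliary and C4 by ring control, without a resolution.

Assumption: 3,4-dimethoxybenzyl bromide is bought and used fresh, since it degrades on storage.

Step 1
Reactants: 1 (S)-4-benzyl-1,3-oxazolidin-2-one; 2 methyl 4-chloro-4-oxobutanoate
Product: 3 methyl 4-[(4S)-4-benzyl-2-oxo-1,3-oxazolidin-3-yl]-4-oxobutanoate
Conditions: Et3N, 4-(dimethylamino)pyridine (cat.), CH2Cl2, 0 °C → rt
Reagents that add atoms: none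
Why: N-acylation of an oxazolidinone by an acid chloride under amine catalysis is routine and leaves the stereocentre of the auxiliary untouched.

Step 2
Reactants: 3 methyl 4-[(4S)-4-benzyl-2-oxo-1,3-oxazolidin-3-yl]-4-oxobutanoate
Product: 5 methyl (3R)-4-[(4S)-4-benzyl-2-oxo-1,3-oxazolidin-3-yl]-3-(hydroxymethyl)-4-oxobutanoate, via trichlorotitanium Z-enolate 4 (not isolated)
Conditions: TiCl4, i-Pr2NEt, CH2Cl2, 0 °C; then 1,3,5-trioxane, TiCl4, 0 °C; aq NH4Cl
Reagents that add atoms: 1,3,5-trioxane, C1OCOCO1
Why: In this Evans-type auxiliary-controlled titanium enolate hydroxymethylation the imide is enolised selectively over the ester, and TiCl4-activated formaldehyde attacks the chelated Z-enolate on the face away from the benzyl group of the (S)-auxiliary, which sets C3 as R.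

Step 3
Reactants: 5 methyl (3R)-4-[(4S)-4-benzyl-2-oxo-1,3-oxazolidin-3-yl]-3-(hydroxymethyl)-4-oxobutanoate
Product: 8 (3R)-5-oxooxolane-3-carboxylic acid [(R)-paraconic acid], via peroxy acid 6 (not isolated), via hydroxy half-ester 7 (not isolated)
Conditions: LiOH, H2O2, THF/H2O, 0 °C; Na2SO3; CH2Cl2 extraction of 1; HCl to pH 1, rt
Reagents that add atoms: hydrogen peroxide (acting as LiOOH), OO
Why: Hydroperoxide cleavage of an N-acyl oxazolidinone attacks the exocyclic carbonyl without touching C3 and returns the auxiliary, and on acidification the γ-hydroxy ester lactonises, so the cleavage is run while the β-oxygen is still a poor leaving group.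

Step 4
Reactants: 8 (3R)-5-oxooxolane-3-carboxylic acid; 9 3,4-dimethoxybenzyl bromide
Product: 11 (3R,4R)-4-[(3,4-dimethoxyphenyl)methyl]-5-oxooxolane-3-carboxylic acid (trans), via dilithium dianion 10 (not isolated)
Conditions: LiN(SiMe3)2 (2.2 equiv), THF, −78 °C; 9, −78 → −20 °C; 1 M HCl
Reagents that add atoms: none
Why: In this carboxylate/lactone-enolate dianion alkylation (the type used for α-alkylation of paraconic acids) the carboxylate protects its own α-proton so that only the lactone CH2 is deprotonated, and the benzylic bromide approaches anti to the C3 carboxylate, setting C4 as R in the arrangement that is also the more stable one.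

Step 5
Reactants: 11 (3R,4R)-4-[(3,4-dimethoxyphenyl)methyl]-5-oxooxolane-3-carboxylic acid
Product: 13 (3R,4R)-4-[(3,4-dimethoxyphenyl)methyl]-3-(hydroxymethyl)oxolan-2-one (cis), via dihydroxy acid 12 (not isolated)
Conditions: LiBEt3H (3.3 equiv), THF, −78 → 0 °C; then 2 M HCl, rt
Reagents that add atoms: none
Why: Chemoselective trialkylborohydride reduction of a lactone beside an inert lithium carboxylate (as in hemiester-to-lactone conversions), followed by acid lactonisation of the only γ-hydroxyl, moves the carbonyl from C5 to C2 without touching a stereocentre, and because the ring now contains C2 in place of the hydroxymethyl carbon, the trans acid becomes the cis-3,4-disubstituted lactone.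

Step 6
Reactants: 13 (3R,4R)-4-[(3,4-dimethoxyphenyl)methyl]-3-(hydroxymethyl)oxolan-2-one
Product: 14 (3R,4R)-3-{[tert-butyl(diphenyl)silyl]oxymethyl}-4-[(3,4-dimethoxyphenyl)methyl]oxolan-2-one (cis)
Conditions: t-BuPh2SiCl, imidazole, CH2Cl2, 0 °C → rt
Reagents that add atoms: tert-butyl(chloro)diphenylsilane, CC(C)(C)[Si](Cl)(c1ccccc1)c1ccccc1
Why: Standard silylation of a primary alcohol, in which imidazole is too weak a base to epimerise C3 of the cis-lactone.

Step 7
Reactants: 14 (3R,4R)-3-{[tert-butyl(diphenyl)silyl]oxymethyl}-4-[(3,4-dimethoxyphenyl)methyl]oxolan-2-one; 15 5-bromo-1,2,3-trimethoxybenzene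
Product: 18 (2R,3R)-2-{[tert-butyl(diphenyl)silyl]oxymethyl}-3-[(3,4-dimethoxyphenyl)methyl]-4-hydroxy-1-(3,4,5-trimethoxyphenyl)butan-1-one, via aryllithium 16 (not isolated), via lithium lactolate 17 (not isolated)
Conditions: 15, n-BuLi, THF, −78 °C; then 14, −78 °C; AcOH in THF at −78 °C
Reagents that add atoms: none
Why: Bromine–lithium exchange is followed by single addition of the aryllithium to the γ-lactone, where the tetrahedral lactolate persists at −78 °C and blocks a second addition, and the cold acidic quench avoids enolisation at C3, β-elimination of the silyloxy group and silyl migration.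

Step 8
Reactants: 18 (2R,3R)-2-{[tert-butyl(diphenyl)silyl]oxymethyl}-3-[(3,4-dimethoxyphenyl)methyl]-4-hydroxy-1-(3,4,5-trimethoxyphenyl)butan-1-one
Product: 21 tert-butyl{[(2R,3R,4R)-4-[(3,4-dimethoxyphenyl)methyl]-2-(3,4,5-trimethoxyphenyl)oxolan-3-yl]methoxy}diphenylsilane (all-cis), via cyclic hemiketal 19 (not isolated), via oxocarbenium ion 20 (not isolated)
Conditions: Et3SiH (5 equiv), then BF3·OEt2 (2 equiv), CH2Cl2, −78 → −40 °C; Et3N added cold, then aq NaHCO3
Reagents that add atoms: none
Why: The C5 hydroxyl adds to the aryl ketone in a 5-exo-trig closure to give hemiketal 19, BF3 abstracts the C2 hydroxyl, and the aryl-stabilised oxocarbenium ion 20 accepts hydride from Et3SiH at C2, so the O1–C2 bond, the oxolane ring and the C2 stereocentre are made in one flask. The closest known reaction type is the silane/Lewis acid reduction of lactols formed from aryllithiums and lactones, familiar from C-aryl glycoside and oxolane lignan chemistry. C2 is set by substrate control: the C3 silyloxymethyl group and the C4 benzyl group lie on the same face of the nearly planar cation, hydride is delivered to the opposite face, and the aryl group is turned cis to both, giving 2R. The outcome is kinetic, which is essential because the all-cis isomer is the least stable one and would be lost in an equilibrating acid closure. Hydride capture must outrun loss of the C3 proton (enol ether formation would scramble C3), which is secured by having excess silane present before BF3·OEt2 is added at −78 °C, and the product must not ionise again, which is helped by the two meta-methoxy groups that temper the donor power of the aryl ring and by the cold amine quench. The tert-butyldiphenylsilyl ether should tolerate BF3·OEt2 at this temperature and enlarges the steric bias.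

Step 9
Reactants: 21 tert-butyl{[(2R,3R,4R)-4-[(3,4-dimethoxyphenyl)methyl]-2-(3,4,5-trimethoxyphenyl)oxolan-3-yl]methoxy}diphenylsilane
Product: 22 [(2R,3R,4R)-4-[(3,4-dimethoxyphenyl)methyl]-2-(3,4,5-trimethoxyphenyl)oxolan-3-yl]methanol (target)
Conditions: Bu4NF, THF, 0 °C → rt
Reagents that add atoms: none
Why: Fluoride cleavage of the silyl ether runs under non-acidic conditions, so the acid-sensitive all-cis benzylic ether is not re-ionised and no stereocentre is touched.

Compound list
1 | (S)-4-benzyl-1,3-oxazolidin-2-one | O=C1N[C@@H](Cc2ccccc2)CO1 | starting material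
2 | methyl 4-chloro-4-oxobutanoate | COC(=O)CCC(=O)Cl | starting material
3 | methyl 4-[(4S)-4-benzyl-2-oxo-1,3-oxazolidin-3-yl]-4-oxobutanoate | COC(=O)CCC(=O)N1C(=O)OC[C@@H]1Cc1ccccc1 | intermediate
4 | trichlorotitanium (Z)-enolate of 3 | COC(=O)C/C=C(\O[Ti](Cl)(Cl)Cl)N1C(=O)OC[C@@H]1Cc1ccccc1 | intermediate
5 | methyl (3R)-4-[(4S)-4-benzyl-2-oxo-1,3-oxazolidin-3-yl]-3-(hydroxymethyl)-4-oxobutanoate | COC(=O)C[C@H](CO)C(=O)N1C(=O)OC[C@@H]1Cc1ccccc1 | intermediate
6 | (2R)-2-(hydroxymethyl)-4-methoxy-4-oxobutaneperoxoic acid | COC(=O)C[C@H](CO)C(=O)OO | intermediate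
7 | (2R)-2-(hydroxymethyl)-4-methoxy-4-oxobutanoic acid | COC(=O)C[C@H](CO)C(=O)O | intermediate
8 | (3R)-5-oxooxolane-3-carboxylic acid, (R)-paraconic acid | O=C1C[C@H](CO1)C(=O)O | intermediate
9 | 3,4-dimethoxybenzyl bromide, 4-(bromomethyl)-1,2-dimethoxybenzene | COc1ccc(CBr)cc1OC | starting material
10 | dilithium carboxylate/lactone-enolate dianion of 8 | [Li+].[Li+].[O-]C(=O)[C@H]1COC([O-])=C1 | intermediate
11 | (3R,4R)-4-[(3,4-dimethoxyphenyl)methyl]-5-oxooxolane-3-carboxylic acid, trans | OC(=O)[C@H]1COC(=O)[C@@H]1Cc1ccc(OC)c(OC)c1 | intermediate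
12 | (2R,3R)-3-[(3,4-dimethoxyphenyl)methyl]-4-hydroxy-2-(hydroxymethyl)butanoic acid | OC(=O)[C@@H](CO)[C@H](CO)Cc1ccc(OC)c(OC)c1 | intermediate
13 | (3R,4R)-4-[(3,4-dimethoxyphenyl)methyl]-3-(hydroxymethyl)oxolan-2-one, cis | O=C1OC[C@H](Cc2ccc(OC)c(OC)c2)[C@@H]1CO | intermediate
14 | (3R,4R)-3-{[tert-butyl(diphenyl)silyl]oxymethyl}-4-[(3,4-dimethoxyphenyl)methyl]oxolan-2-one, cis | O=C1OC[C@H](Cc2ccc(OC)c(OC)c2)[C@@H]1CO[Si](c1ccccc1)(c1ccccc1)C(C)(C)C | intermediate
15 | 5-bromo-1,2,3-trimethoxybenzene | COc1cc(Br)cc(OC)c1OC | starting material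
16 | 3,4,5-trimethoxyphenyllithium | [Li]c1cc(OC)c(OC)c(OC)c1 | intermediate
17 | lithium (3R,4R)-3-{[tert-butyl(diphenyl)silyl]oxymethyl}-4-[(3,4-dimethoxyphenyl)methyl]-2-(3,4,5-trimethoxyphenyl)oxolan-2-olate | [Li+].[O-]C1(c2cc(OC)c(OC)c(OC)c2)OC[C@H](Cc2ccc(OC)c(OC)c2)[C@@H]1CO[Si](c1ccccc1)(c1ccccc1)C(C)(C)C | intermediate
18 | (2R,3R)-2-{[tert-butyl(diphenyl)silyl]oxymethyl}-3-[(3,4-dimethoxyphenyl)methyl]-4-hydroxy-1-(3,4,5-trimethoxyphenyl)butan-1-one | O=C(c1cc(OC)c(OC)c(OC)c1)[C@@H](CO[Si](c1ccccc1)(c1ccccc1)C(C)(C)C)[C@@H](Cc1ccc(OC)c(OC)c1)CO | intermediate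
19 | (3R,4R)-3-{[tert-butyl(diphenyl)silyl]oxymethyl}-4-[(3,4-dimethoxyphenyl)methyl]-2-(3,4,5-trimethoxyphenyl)oxolan-2-ol, both C2 epimers | OC1(c2cc(OC)c(OC)c(OC)c2)OC[C@H](Cc2ccc(OC)c(OC)c2)[C@@H]1CO[Si](c1ccccc1)(c1ccccc1)C(C)(C)C | intermediate
20 | (3R,4R)-2-aryl-3,4-dihydro-5H-oxolium (oxocarbenium) hydroxytrifluoroborate derived from 19 | COc1cc(cc(OC)c1OC)C1=[O+]C[C@H](Cc2ccc(OC)c(OC)c2)[C@@H]1CO[Si](c1ccccc1)(c1ccccc1)C(C)(C)C.O[B-](F)(F)F | intermediate
21 | tert-butyl{[(2R,3R,4R)-4-[(3,4-dimethoxyphenyl)methyl]-2-(3,4,5-trimethoxyphenyl)oxolan-3-yl]methoxy}diphenylsilane, all-cis | O1[C@@H](c2cc(OC)c(OC)c(OC)c2)[C@@H](CO[Si](c2ccccc2)(c2ccccc2)C(C)(C)C)[C@@H](Cc2ccc(OC)c(OC)c2)C1 | intermediate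
22 | [(2R,3R,4R)-4-[(3,4-dimethoxyphenyl)methyl]-2-(3,4,5-trimethoxyphenyl)oxolan-3-yl]methanol | COc1ccc(C[C@H]2CO[C@@H](c3cc(OC)c(OC)c(OC)c3)[C@H]2CO)cc1OC | target

Total step count: 9. Longest linear sequence: 9 steps (from 1 and 2 to 22). Compound 15 enters in step 7 after lithiation in the same flask.

Steps most likely to fail

**Step 8.** Proton loss from C3 of the cation, eroded facial selectivity, or renewed ionisation of the benzylic ether could reduce the share of the all-cis isomer.
- The fallback sets out from 18 and comes back at 21. It fixes C2 by reagent control and closes the ring at the other ether bond, O1–C5, by SN2.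
- Corey–Bakshi–Shibata reduction uses BH3·SMe2 and 1-methyl-3,3-diphenyltetrahydro-1H,3H-pyrrolo[1,2-c][1,3,2]oxazaborole (as whichever enantiomer delivers the R benzylic alcohol) in THF, with the aryl ring taking the role of the large group. It should give the (1R,2R,3R)-1,4-diol F1.
- Selective sulfonylation of the primary hydroxyl (TsCl, pyridine, 0 °C) should give the primary monotosylate F2.
- NaH in THF then closes the ring by a 5-exo-tet Williamson etherification that leaves C2 untouched.

**Step 4.** Sluggish or repeated alkylation of the poorly soluble dianion, or modest anti selectivity, could limit this step.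
- The fallback sets out from 8 and comes back at 11. It replaces the halide by the more reactive aldehyde and removes the extra oxygen afterwards.
- Aldol addition of dianion 10 to 3,4-dimethoxybenzaldehyde (THF, −78 °C) should give the trans benzylic carbinol acid F3 as a mixture at the carbinol carbon.
- Hydrogenolysis of the electron-rich benzylic alcohol (H2, Pd/C, AcOH) then erases that centre and delivers 11.

**Step 7.** Enolisation of the lactone by the basic aryllithium (with epimerisation at C3 or β-elimination) or over-addition could erode the material.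
- The fallback sets out from 14 and comes back at 18 by a Weinreb ketone synthesis.
- Aminolysis of the lactone (MeNH(OMe)·HCl, Me3Al, CH2Cl2) should give the hydroxy Weinreb amide F4.
- This is capped at once (Et3SiCl, imidazole) as the triethylsilyl ether F5 to prevent relactonisation.
- The less basic 3,4,5-trimethoxyphenylmagnesium bromide F6 (from 15 and Mg in THF) adds once through the chelated adduct to give the bis-silylated ketone F7.
- AcOH/THF/H2O removes only the triethylsilyl group to return 18.

Further compounds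
F1 | step 8 | (1R,2R,3R)-2-{[tert-butyl(diphenyl)silyl]oxymethyl}-3-[(3,4-dimethoxyphenyl)methyl]-1-(3,4,5-trimethoxyphenyl)butane-1,4-diol | O[C@@H](c1cc(OC)c(OC)c(OC)c1)[C@@H](CO[Si](c1ccccc1)(c1ccccc1)C(C)(C)C)[C@@H](Cc1ccc(OC)c(OC)c1)CO
F2 | step 8 | (2R,3R,4R)-3-{[tert-butyl(diphenyl)silyl]oxymethyl}-2-[(3,4-dimethoxyphenyl)methyl]-4-hydroxy-4-(3,4,5-trimethoxyphenyl)butyl 4-methylbenzenesulfonate | O[C@@H](c1cc(OC)c(OC)c(OC)c1)[C@@H](CO[Si](c1ccccc1)(c1ccccc1)C(C)(C)C)[C@@H](Cc1ccc(OC)c(OC)c1)COS(=O)(=O)c1ccc(C)cc1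
F3 | step 4 | (3R,4S)-4-[(3,4-dimethoxyphenyl)(hydroxy)methyl]-5-oxooxolane-3-carboxylic acid, trans on the ring, both carbinol epimers | OC(=O)[C@H]1COC(=O)[C@@H]1C(O)c1ccc(OC)c(OC)c1
F4 | step 7 | (2R,3R)-2-{[tert-butyl(diphenyl)silyl]oxymethyl}-3-[(3,4-dimethoxyphenyl)methyl]-4-hydroxy-N-methoxy-N-methylbutanamide | CON(C)C(=O)[C@@H](CO[Si](c1ccccc1)(c1ccccc1)C(C)(C)C)[C@@H](Cc1ccc(OC)c(OC)c1)CO
F5 | step 7 | (2R,3R)-2-{[tert-butyl(diphenyl)silyl]oxymethyl}-3-[(3,4-dimethoxyphenyl)methyl]-N-methoxy-N-methyl-4-(triethylsilyloxy)butanamide | CON(C)C(=O)[C@@H](CO[Si](c1ccccc1)(c1ccccc1)C(C)(C)C)[C@@H](Cc1ccc(OC)c(OC)c1)CO[Si](CC)(CC)CC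
F6 | step 7 | 3,4,5-trimethoxyphenylmagnesium bromide | COc1cc([Mg]Br)cc(OC)c1OC
F7 | step 7 | (2R,3R)-2-{[tert-butyl(diphenyl)silyl]oxymethyl}-3-[(3,4-dimethoxyphenyl)methyl]-4-(triethylsilyloxy)-1-(3,4,5-trimethoxyphenyl)butan-1-one | O=C(c1cc(OC)c(OC)c(OC)c1)[C@@H](CO[Si](c1ccccc1)(c1ccccc1)C(C)(C)C)[C@@H](Cc1ccc(OC)c(OC)c1)CO[Si](CC)(CC)CC
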